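**Retrosynthetic overview**

1. The oxane is numbered O1, C2 (aryl), C3, C4 (OH), C5, C6 (arylethyl). The plan rests on C2: it is bonded to O1 and benzylic to an electron-rich 4-oxy-3-methoxyphenyl ring, so in an open-chain benzyl ether its CH2 gives up hydride to DDQ.
2. Target 19 ⇐ oxan-4-one 17, by equatorial hydride delivery (axial C4–OH) and release of both phenols in one operation.
3. 17 ⇐ enol acetate 14, by the C2–C3 disconnection; the oxane, the only ring formed, is closed here.
4. 14 ⇐ alkyne 13 (Ru-catalysed AcOH addition) ⇐ (S)-homopropargylic alcohol 8 + vanillyl trichloroacetimidate 12 (from vanillin 9).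
5. 8 ⇐ aldehyde 5 (from eugenol 1) + allenylboronate 6; the catalytic asymmetric propargylation sets C6.

Key step: step 10

Assumption: (R)-TRIP phosphoric acid is taken to direct the allenylboronate to the Re face of aldehyde 5, as with other aldehydes, which here means the (S)-carbinol; the configuration of 8 is to be checked by Mosher ester analysis, and the mirror-image catalyst serves if the check requires it.

**Route**

Step 1
Reactants: 1 eugenol (4-allyl-2-methoxyphenol)
Product: 2 4-allyl-2-methoxyphenyl pivalate
Conditions: PivCl, Et3N, DMAP (cat.), CH2Cl2, 0 °C → rt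
Reagents that add atoms: pivaloyl chloride, CC(C)(C)C(Cl)=O
Why: DMAP-catalysed acylation of the phenol; the hindered aryl ester makes this guaiacol ring electron-poor, so that it will later resist DDQ.

Step 2
Reactants: 2 4-allyl-2-methoxyphenyl pivalate
Product: 4 4-(3-hydroxypropyl)-2-methoxyphenyl pivalate, via alkylborane 3 (not isolated)
Conditions: 9-BBN, THF, 0 °C → rt; then NaBO3·4H2O, H2O, rt
Reagents that add atoms: sodium perborate (used as NaBO3·4H2O), [Na+].[O-]OB=O
Why: Hydroboration–oxidation; 9-BBN adds to the terminal carbon of the allyl group with anti-Markovnikov selectivity, and the mild perborate oxidation of the C–B bond should spare the aryl pivalate.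

Step 3
Reactants: 4 4-(3-hydroxypropyl)-2-methoxyphenyl pivalate
Product: 5 2-methoxy-4-(3-oxopropyl)phenyl pivalate
Conditions: TEMPO (cat.), PhI(OAc)2, CH2Cl2, rt
Reagents that add atoms: none
Why: Nitroxyl-catalysed oxidation of a primary alcohol stops at the aldehyde and leaves the ester and the arene untouched.

Step 4
Reactants: 5 2-methoxy-4-(3-oxopropyl)phenyl pivalate; 6 allenylboronic acid pinacol ester
Product: 8 4-[(3S)-3-hydroxyhex-5-yn-1-yl]-2-methoxyphenyl pivalate, via pinacol borate ester 7 (not isolated)
Conditions: (R)-TRIP phosphoric acid [(R)-3,3′-bis(2,4,6-triisopropylphenyl)-1,1′-binaphthyl-2,2′-diyl hydrogen phosphate] (10 mol%), 4 Å MS, toluene, 0 °C; aqueous work-up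
Reagents that add atoms: none
Why: Chiral Brønsted acid-catalysed propargylation of an aldehyde with an allenylboronate through a closed six-membered SE2′ transition state; the phosphoric acid binds the boronate oxygen and the formyl hydrogen and shields one face, so C–C bond formation on the Re face should set the (S)-carbinol that becomes C6.

Step 5
Reactants: 9 vanillin (4-hydroxy-3-methoxybenzaldehyde)
Product: 10 4-(tert-butyldimethylsilyloxy)-3-methoxybenzaldehyde
Conditions: TBSCl, imidazole, DMF, rt
Reagents that add atoms: tert-butyldimethylsilyl chloride, CC(C)(C)[Si](C)(C)Cl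
Why: Standard silylation of a phenol; the silyl ether keeps this ring electron-rich for the later oxidation.

Step 6
Reactants: 10 4-(tert-butyldimethylsilyloxy)-3-methoxybenzaldehyde
Product: 11 [4-(tert-butyldimethylsilyloxy)-3-methoxyphenyl]methanol
Conditions: NaBH4, MeOH/THF, 0 °C
Reagents that add atoms: none
Why: Borohydride reduction of an aromatic aldehyde, short and cold enough to leave the aryl silyl ether in place.

Step 7
Reactants: 11 [4-(tert-butyldimethylsilyloxy)-3-methoxyphenyl]methanol
Product: 12 4-(tert-butyldimethylsilyloxy)-3-methoxybenzyl 2,2,2-trichloroacetimidate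
Conditions: Cl3CCN, DBU (cat.), CH2Cl2, 0 °C; used without storage
Reagents that add atoms: trichloroacetonitrile, N#CC(Cl)(Cl)Cl
Why: Base-catalysed addition of the benzylic alcohol to the nitrile gives the imidate under conditions that do not affect the aryl silyl ether.

Step 8
Reactants: 8 4-[(3S)-3-hydroxyhex-5-yn-1-yl]-2-methoxyphenyl pivalate; 12 4-(tert-butyldimethylsilyloxy)-3-methoxybenzyl 2,2,2-trichloroacetimidate
Product: 13 4-[(3S)-3-{[4-(tert-butyldimethylsilyloxy)-3-methoxybenzyl]oxy}hex-5-yn-1-yl]-2-methoxyphenyl pivalate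
Conditions: La(OTf)3 (cat.), toluene, rt
Reagents that add atoms: none
Why: Acid-catalysed O-benzylation with a trichloroacetimidate; the stabilised benzylic cation is captured by the secondary alcohol without base, so the aryl pivalate survives, and no bond at the carbinol carbon is broken, so its configuration is kept.

Step 9
Reactants: 13 4-[(3S)-3-{[4-(tert-butyldimethylsilyloxy)-3-methoxybenzyl]oxy}hex-5-yn-1-yl]-2-methoxyphenyl pivalate
Product: 14 (4S)-4-{[4-(tert-butyldimethylsilyloxy)-3-methoxybenzyl]oxy}-6-[3-methoxy-4-(pivaloyloxy)phenyl]hex-1-en-2-yl acetate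
Conditions: [RuCl2(p-cymene)]2 (cat.), tri(2-furyl)phosphine, Na2CO3 (cat.), AcOH, toluene, 80 °C
Reagents that add atoms: acetic acid, CC(=O)O
Why: Ruthenium-catalysed Markovnikov hydroacyloxylation of a terminal alkyne; with the electron-poor furylphosphine the carboxylate adds to the internal alkyne carbon and should give the 2-acetoxy-1-alkene while ether, ester and silyl ether are left alone.

Step 10
Reactants: 14 (4S)-4-{[4-(tert-butyldimethylsilyloxy)-3-methoxybenzyl]oxy}-6-[3-methoxy-4-(pivaloyloxy)phenyl]hex-1-en-2-yl acetate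
Product: 17 (2S,6S)-2-[4-(tert-butyldimethylsilyloxy)-3-methoxyphenyl]-6-{2-[3-methoxy-4-(pivaloyloxy)phenyl]ethyl}oxan-4-one, via aryl oxocarbenium ion 15 (not isolated), via O-acetyl oxocarbenium ion 16 (not isolated)
Conditions: DDQ, 2,6-dichloropyridine, 4 Å MS, ClCH2CH2Cl, rt; then aq. NaHCO3
Reagents that add atoms: none
Why: DDQ takes an electron from the 4-silyloxy-3-methoxybenzyl ether and then a hydrogen atom from its CH2 (net hydride abstraction) to give the E-configured aryl oxocarbenium ion 15; the closest known reaction type is the DDQ-mediated oxidative C–H cleavage of electron-rich benzylic ethers with intramolecular enol acetate capture to cis-2,6-disubstituted oxan-4-ones. The terminal enol acetate carbon adds to the oxocarbenium carbon in a 6-endo-trig closure that forms C2–C3 and the oxane ring, and the O-acetyl oxocarbenium ion 16 then gives up its acetyl group to the hydroquinone anion. The new stereocentre C2 is controlled by C6: in the chair transition state the C6 arylethyl chain is equatorial and the E geometry of the oxocarbenium ion places the aryl group equatorial as well, so C2 should form cis to C6 with the (S) configuration. The step needs chemoselectivity between the two arenes, which the pivalate secures by raising the oxidation potential of the distal ring, whose benzylic carbon also carries no oxygen to stabilise a cation. 2,6-Dichloropyridine buffers the acidic hydroquinone so that the aryl silyl ether and the enol acetate are not cleaved, and the product should resist a second oxidation because the carbonyl group destabilises a cation at C2.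

Step 11
Reactants: 17 (2S,6S)-2-[4-(tert-butyldimethylsilyloxy)-3-methoxyphenyl]-6-{2-[3-methoxy-4-(pivaloyloxy)phenyl]ethyl}oxan-4-one
Product: 18 4-{2-[(2S,4S,6S)-6-[4-(tert-butyldimethylsilyloxy)-3-methoxyphenyl]-4-hydroxyoxan-2-yl]ethyl}-2-methoxyphenyl pivalate
Conditions: LiBH(s-Bu)3, THF, −78 °C; then H2O
Reagents that add atoms: none
Why: Diastereoselective ketone reduction with a bulky trialkylborohydride; it approaches the chair oxan-4-one from the equatorial direction, away from the axial hydrogens at C2 and C6, so the C4 hydroxyl should end up axial, trans to both equatorial substituents (4S), and at −78 °C the aryl pivalate is not reduced.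

Step 12
Reactants: 18 4-{2-[(2S,4S,6S)-6-[4-(tert-butyldimethylsilyloxy)-3-methoxyphenyl]-4-hydroxyoxan-2-yl]ethyl}-2-methoxyphenyl pivalate
Product: 19 (2S,4S,6S)-2-(4-hydroxy-3-methoxyphenyl)-6-[2-(4-hydroxy-3-methoxyphenyl)ethyl]oxan-4-ol
Conditions: K2CO3, MeOH (degassed), rt → 40 °C; then aq. NH4Cl
Reagents that add atoms: none
Why: Base-mediated methanolysis; methoxide attacks the pivalate carbonyl and the silicon of the aryl silyl ether, each with a phenoxide as leaving group, so both phenols should be freed in one operation without touching the three stereocentres.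

**Compound list**

1 | eugenol (4-allyl-2-methoxyphenol) | C=CCc1ccc(O)c(OC)c1 | starting material
2 | 4-allyl-2-methoxyphenyl pivalate | C=CCc1ccc(OC(=O)C(C)(C)C)c(OC)c1 | intermediate
3 | 9-[3-(3-methoxy-4-pivaloyloxyphenyl)propyl]-9-borabicyclo[3.3.1]nonane | COc1cc(CCCB2C3CCCC2CCC3)ccc1OC(=O)C(C)(C)C | intermediate (not isolated)
4 | 4-(3-hydroxypropyl)-2-methoxyphenyl pivalate | COc1cc(CCCO)ccc1OC(=O)C(C)(C)C | intermediate
5 | 2-methoxy-4-(3-oxopropyl)phenyl pivalate | COc1cc(CCC=O)ccc1OC(=O)C(C)(C)C | intermediate
6 | allenylboronic acid pinacol ester | C=C=CB1OC(C)(C)C(C)(C)O1 | starting material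
7 | pinacol borate ester of the (S)-homopropargylic alcohol | COc1cc(CC[C@H](OB2OC(C)(C)C(C)(C)O2)CC#C)ccc1OC(=O)C(C)(C)C | intermediate (not isolated)
8 | 4-[(3S)-3-hydroxyhex-5-yn-1-yl]-2-methoxyphenyl pivalate | COc1cc(CC[C@H](O)CC#C)ccc1OC(=O)C(C)(C)C | intermediate
9 | vanillin | COc1cc(C=O)ccc1O | starting material
10 | 4-(tert-butyldimethylsilyloxy)-3-methoxybenzaldehyde | COc1cc(C=O)ccc1O[Si](C)(C)C(C)(C)C | intermediate
11 | [4-(tert-butyldimethylsilyloxy)-3-methoxyphenyl]methanol | COc1cc(CO)ccc1O[Si](C)(C)C(C)(C)C | intermediate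
12 | 4-(tert-butyldimethylsilyloxy)-3-methoxybenzyl 2,2,2-trichloroacetimidate | COc1cc(COC(=N)C(Cl)(Cl)Cl)ccc1O[Si](C)(C)C(C)(C)C | intermediate
13 | 4-[(3S)-3-{[4-(tert-butyldimethylsilyloxy)-3-methoxybenzyl]oxy}hex-5-yn-1-yl]-2-methoxyphenyl pivalate | COc1cc(CC[C@H](OCc2ccc(O[Si](C)(C)C(C)(C)C)c(OC)c2)CC#C)ccc1OC(=O)C(C)(C)C | intermediate
14 | (4S)-4-{[4-(tert-butyldimethylsilyloxy)-3-methoxybenzyl]oxy}-6-[3-methoxy-4-(pivaloyloxy)phenyl]hex-1-en-2-yl acetate | COc1cc(CC[C@H](OCc2ccc(O[Si](C)(C)C(C)(C)C)c(OC)c2)CC(=C)OC(C)=O)ccc1OC(=O)C(C)(C)C | intermediate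
15 | (E)-aryl oxocarbenium ion formed from 14 by loss of hydride | COc1cc(CC[C@H](/[O+]=C/c2ccc(O[Si](C)(C)C(C)(C)C)c(OC)c2)CC(=C)OC(C)=O)ccc1OC(=O)C(C)(C)C | intermediate (not isolated)
16 | O-acetyl oxocarbenium ion of the cyclised oxan-4-one | COc1cc(CC[C@H]2CC(=[O+]C(C)=O)C[C@@H](c3ccc(O[Si](C)(C)C(C)(C)C)c(OC)c3)O2)ccc1OC(=O)C(C)(C)C | intermediate (not isolated)
17 | (2S,6S)-2-[4-(tert-butyldimethylsilyloxy)-3-methoxyphenyl]-6-{2-[3-methoxy-4-(pivaloyloxy)phenyl]ethyl}oxan-4-one | COc1cc(CC[C@H]2CC(=O)C[C@@H](c3ccc(O[Si](C)(C)C(C)(C)C)c(OC)c3)O2)ccc1OC(=O)C(C)(C)C | intermediate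
18 | 4-{2-[(2S,4S,6S)-6-[4-(tert-butyldimethylsilyloxy)-3-methoxyphenyl]-4-hydroxyoxan-2-yl]ethyl}-2-methoxyphenyl pivalate | COc1cc(CC[C@H]2C[C@H](O)C[C@@H](c3ccc(O[Si](C)(C)C(C)(C)C)c(OC)c3)O2)ccc1OC(=O)C(C)(C)C | intermediate
19 | (2S,4S,6S)-2-(4-hydroxy-3-methoxyphenyl)-6-[2-(4-hydroxy-3-methoxyphenyl)ethyl]oxan-4-ol | COc1cc(CC[C@H]2C[C@H](O)C[C@@H](c3ccc(O)c(OC)c3)O2)ccc1O | target

**Step count**

Total steps: 12. Longest linear sequence: 9 (steps 1–4 and 8–12, from eugenol).

**Steps most likely to fail**

Step 10 (key step). Electron transfer from a silyloxy-substituted ring may be slow. The oxocarbenium ion may also pass its silyl group to the hydroquinone anion and collapse to a quinone methide before the enol acetate captures it, or oxidation may continue beyond the ring closure. The fallback generates the same cation without an oxidant. It sets out from 8, which is silylated (Et3SiCl, imidazole, CH2Cl2) to the triethylsilyl ether F1. The ruthenium-catalysed addition of acetic acid used in step 9 converts F1 into the silyl ether enol acetate F2. Condensation of F2 with aldehyde 10 under TMSOTf (cat.) in CH2Cl2 at −78 °C should give oxocarbenium ion 15 by loss of the silyl group and the aldehyde oxygen. Prins-type closure through the same chair then returns to the route at 17.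

Step 4. Facial discrimination may be incomplete with an unbranched aliphatic aldehyde, so the enantiomeric purity of C6 would be eroded. The fallback sets the centre by resolution and sets out from 5. Corey–Chaykovsky epoxidation (Me3SI, KN(SiMe3)2, THF, −10 °C) gives the racemic epoxide F3. Hydrolytic kinetic resolution with the chiral (salen)Co(OAc) complex [salen = N,N′-bis(3,5-di-tert-butylsalicylidene)-1,2-cyclohexanediamine] and 0.55 equiv of water, using the catalyst enantiomer that hydrolyses the (R)-epoxide, leaves the (S)-epoxide F4. Opening of F4 at the terminal carbon with lithium trimethylsilylacetylide and BF3·OEt2 (THF, −78 °C) gives the silylalkyne F5 with the carbinol centre untouched. Desilylation with Bu4NF buffered with AcOH (THF, 0 °C) returns to the route at 8.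

Step 8. The electron-rich imidate may rearrange to the N-benzyl trichloroacetamide or oligomerise by ring alkylation faster than the hindered secondary alcohol is benzylated, and acid may loosen the aryl silyl ether. The fallback forms the same C–O bond by reductive etherification. It sets out from 8, which is converted (Me3SiCl, Et3N, CH2Cl2) into the trimethylsilyl ether F6. Treatment of F6 with aldehyde 10, Et3SiH and TMSOTf (cat.) in CH2Cl2 at −78 °C should give the mixed silyl acetal and then the oxocarbenium ion. The silane should reduce this ion at low temperature before the alkyne can add to it, and the product rejoins the route at 13.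

**Further compounds**

F1 | step 10 | 2-methoxy-4-[(3S)-3-(triethylsilyloxy)hex-5-yn-1-yl]phenyl pivalate | COc1cc(CC[C@H](O[Si](CC)(CC)CC)CC#C)ccc1OC(=O)C(C)(C)C
F2 | step 10 | (4S)-6-[3-methoxy-4-(pivaloyloxy)phenyl]-4-(triethylsilyloxy)hex-1-en-2-yl acetate | COc1cc(CC[C@H](O[Si](CC)(CC)CC)CC(=C)OC(C)=O)ccc1OC(=O)C(C)(C)C
F3 | step 4 | racemic 2-methoxy-4-[2-(oxiran-2-yl)ethyl]phenyl pivalate | COc1cc(CCC2CO2)ccc1OC(=O)C(C)(C)C
F4 | step 4 | 2-methoxy-4-{2-[(2S)-oxiran-2-yl]ethyl}phenyl pivalate | COc1cc(CC[C@H]2CO2)ccc1OC(=O)C(C)(C)C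
F5 | step 4 | 4-[(3S)-3-hydroxy-6-(trimethylsilyl)hex-5-yn-1-yl]-2-methoxyphenyl pivalate | COc1cc(CC[C@H](O)CC#C[Si](C)(C)C)ccc1OC(=O)C(C)(C)C
F6 | step 8 | 2-methoxy-4-[(3S)-3-(trimethylsilyloxy)hex-5-yn-1-yl]phenyl pivalate | COc1cc(CC[C@H](O[Si](C)(C)C)CC#C)ccc1OC(=O)C(C)(C)C
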